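## Retrosynthetic overview
1. Cut only the aryl C–CH2 bond, not the usual "monomer + CH2O/Mannich C1 unit + monomer" two-bond disconnection. The bridge carbon is a C-methyl group already on the dearomatised half, oxidised (C–H) to an exocyclic methide that the arene captures (dehydrogenative cross-coupling).
2. The electrophilic half is C-methyl-butyrylfilicinic acid, made by dearomative double C-methylation of 3-methylphlorobutyrophenone.
3. The nucleophilic half is the 2-O-methyl ether of the same 3-methylphlorobutyrophenone: mask 4,6-OH, methylate the chelated 2-OH, unmask.
4. The common intermediate comes from 2-methylphloroglucinol and butanoyl chloride (Friedel–Crafts).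
5. No ring is built de novo. Both six-membered rings come from 2-methylphloroglucinol, the cyclohexadienone ring arises by dearomatisation (step 2), and the rings are joined last (steps 6–7, one flask).

**Assumption:** Aspidin has no stereogenic centre (its only sp3 ring carbon is CMe2), so it is achiral and the "single enantiomer" requirement does not apply; the SMILES shows one enol tautomer of a rapidly equilibrating set.

## Route

**Step 1**
Reactants: 1 (2-methylbenzene-1,3,5-triol, 2-methylphloroglucinol); 2 (butanoyl chloride)
Product: 3, 1-(2,4,6-trihydroxy-3-methylphenyl)butan-1-one
Conditions: AlCl3 (4 equiv), CH2Cl2/PhNO2, 0 → 45 °C; ice/HCl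
Reagents that add atoms: butanoyl chloride, CCCC(=O)Cl
Why: Friedel–Crafts C-acylation of a phloroglucinol, where the two free ring CH positions of 1 are symmetry-equivalent (one regioisomer) and the first acyl group deactivates the ring against a second acylation.

**Step 2**
Reactants: 3; 4 (iodomethane, 2.2 equiv)
Product: 5, 2-butanoyl-3,5-dihydroxy-4,6,6-trimethylcyclohexa-2,4-dien-1-one (C-methyl-butyrylfilicinic acid)
Conditions: NaOMe (3.5 equiv), MeI, MeOH, 0 °C → rt; 1 M HCl
Reagents that add atoms: iodomethane, CI (two CH3 incorporated)
Why: Dearomative C-alkylation of the acylphloroglucinol polyanion, in which either order of attack (free CH or C–Me carbon) converges on 5, the new quaternary carbon is CMe2 (no stereocentre), and over-methylation to the tetramethyl trione is limited by MeI stoichiometry.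

**Step 3**
Reactants: 3; 6 (chloromethyl methyl ether, 2.2 equiv)
Product: 7, 1-[2-hydroxy-4,6-bis(methoxymethoxy)-3-methylphenyl]butan-1-one
Conditions: MOMCl, i-Pr2NEt (2.5 equiv), CH2Cl2, 0 °C → rt
Reagents that add atoms: chloromethyl methyl ether, COCCl (two MOM groups)
Why: Regioselective O-alkylation under weak-base conditions, where the para 4-OH reacts first, then the less hindered ortho 6-OH, leaving the 2-OH (flanked by CH3 and C=O) locked in the hydrogen-bond chelate with the ketone.

**Step 4**
Reactants: 7; 4 (iodomethane)
Product: 8, 1-[2-methoxy-4,6-bis(methoxymethoxy)-3-methylphenyl]butan-1-one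
Conditions: MeI (3 equiv), K2CO3, DMF, 45 °C
Reagents that add atoms: iodomethane, CI
Why: Williamson etherification of the only remaining phenol, using K2CO3 in a dipolar aprotic solvent to break the chelate without enolising the ketone or affecting the MOM acetals.

**Step 5**
Reactants: 8
Product: 9, 1-(4,6-dihydroxy-2-methoxy-3-methylphenyl)butan-1-one
Conditions: 3 M aq HCl, MeOH, 50 °C, 1–2 h
Reagents that add atoms: none
Why: Acid acetal (MOM) cleavage, in which the aryl methyl ether and ketone are inert and the large excess of MeOH traps the released formaldehyde as dimethoxymethane, so the acyl-deactivated ring is not methylene-bridged.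

**Step 6 (key step, part 1: methide generation)**
Reactants: 5
Product: 10, 2-butanoyl-3-hydroxy-6,6-dimethyl-4-methylidenecyclohex-2-ene-1,5-dione (exocyclic methide, generated in solution and consumed directly in step 7, not isolated)
Conditions: Ag2O (1.5 equiv, added portionwise), TEMPO (1.0 equiv), THF, 0 °C → rt, dark. Compound 9 (1.5 equiv) is already dissolved in the flask as a spectator.
Reagents that add atoms: none (net loss of 2 H as H2O, Ag2O → 2 Ag)
Why: Proposed new method: Ag(I) oxidises the silver enolate of the strongly acidic vinylogous acid 5 (easier to oxidise than the acyl-deactivated, largely un-ionised phenol 9 sharing the flask) to the C-4 radical, TEMPO couples at C-4, and TEMPO-H is lost across the C4–CH3 bond (the only β-hydrogens available) to give methide 10 with no stereocentre formed; the closest known reaction type is Ag2O/TEMPO dehydrogenation of C-methyl dearomatised acylphloroglucinols to such methides for in situ hetero-Diels–Alder trapping, and the new element is chemoselectivity in the presence of a free phenolic partner.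

**Step 7 (key step, part 2: arene capture, same flask)**
Reactants: 10; 9 (1.5 equiv relative to 5)
Product: 11, aspidin, 2-butanoyl-4-[(3-butanoyl-2,6-dihydroxy-4-methoxy-5-methylphenyl)methyl]-3,5-dihydroxy-6,6-dimethylcyclohexa-2,4-dien-1-one
Conditions: THF, 0 °C → rt, dark, 10 intercepted as it forms; filter through Celite, cold 1 M HCl wash, chromatography (recover excess 9)
Reagents that add atoms: none (all atoms of 9 and 10 are retained)
Why: Proposed new method: the only free ring carbon of 9, flanked by two OH groups, adds to the CH2 terminus of the doubly activated enone 10 (vinylogous Michael/Friedel–Crafts alkylation), and rearomatisation plus re-enolisation give 11, with cross-selectivity fixed by structure (only 5 can become the electrophile, only 9 has a nucleophilic CH) and no stereocentre formed; the closest known reaction type is Michael addition of acylphloroglucinols to alkylidene cyclic β-triketones, and the new element is capture of an oxidatively generated, unsubstituted methide.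

## Compound list
| No. | Name | SMILES | Role |
|---|---|---|---|
| 1 | 2-methylbenzene-1,3,5-triol | Cc1c(O)cc(O)cc1O | starting material |
| 2 | butanoyl chloride | CCCC(=O)Cl | starting material |
| 3 | 1-(2,4,6-trihydroxy-3-methylphenyl)butan-1-one | CCCC(=O)c1c(O)c(C)c(O)cc1O | intermediate |
| 4 | iodomethane | CI | starting material |
| 5 | 2-butanoyl-3,5-dihydroxy-4,6,6-trimethylcyclohexa-2,4-dien-1-one | CCCC(=O)C1=C(O)C(C)=C(O)C(C)(C)C1=O | intermediate |
| 6 | chloromethyl methyl ether | COCCl | starting material |
| 7 | 1-[2-hydroxy-4,6-bis(methoxymethoxy)-3-methylphenyl]butan-1-one | CCCC(=O)c1c(O)c(C)c(OCOC)cc1OCOC | intermediate |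
| 8 | 1-[2-methoxy-4,6-bis(methoxymethoxy)-3-methylphenyl]butan-1-one | CCCC(=O)c1c(OC)c(C)c(OCOC)cc1OCOC | intermediate |
| 9 | 1-(4,6-dihydroxy-2-methoxy-3-methylphenyl)butan-1-one | CCCC(=O)c1c(OC)c(C)c(O)cc1O | intermediate |
| 10 | 2-butanoyl-3-hydroxy-6,6-dimethyl-4-methylidenecyclohex-2-ene-1,5-dione | CCCC(=O)C1=C(O)C(=C)C(=O)C(C)(C)C1=O | intermediate (product of step 6, used in situ in step 7) |
| 11 | aspidin (achiral) | CCCC(=O)C1=C(O)C(Cc2c(O)c(C)c(OC)c(C(=O)CCC)c2O)=C(O)C(C)(C)C1=O | target |

## Summary
- **Total step count:** 7 transformations. Steps 6 and 7 are telescoped in one flask, so there are 6 laboratory operations.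
- **Longest linear sequence:** 5 (steps 1 → 3 → 4 → 5 → 7). The other branch, 1 → 2 → 6 → 7, is 4.

## Three steps most likely to fail
1. **Step 6 (chemoselective oxidation).** Ag2O/TEMPO may attack 9 instead (o-quinone methide from its 4-OH/3-CH3 pair). It may also attack product 11 at the new bridging CH2 or the aryl CH3.
   - **Fallback:** remove the oxidant from the coupling event.
     - C-selenenylate 5 at C-4 (PhSeCl, pyridine) and oxidise to the selenoxide at −78 °C.
     - Destroy excess oxidant, then add 9 and warm.
     - Syn-elimination can only go into the CH3 group, so 10 is released under neutral, oxidant-free conditions.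
2. **Step 7 (capture of the methide).**
   - Methide 10 may dimerise by hetero-Diels–Alder reaction.
   - It may be attacked at C-4 by the enolate of unreacted 5.
   - The bridge in 11 may scramble by retro-Michael exchange to the two symmetrical dimers.
   - **Fallback:** reverse the polarity of the same one-bond disconnection.
     - Formylate 9 at its free CH (Vilsmeier) and reduce to the o-hydroxybenzyl alcohol (NaBH4).
     - Generate the aromatic o-quinone methide thermally or with mild acid.
     - Trap it with butyrylfilicinic acid (from phlorobutyrophenone, 2 equiv MeI, NaOMe), which has a free nucleophilic C-4 H.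
3. **Step 3 (2-OH versus 6-OH discrimination).** Incomplete selectivity would lead to the isomeric methyl ether.
   - **Fallback:** use selective deprotection instead of selective protection.
     - Tribenzylate 3 exhaustively.
     - Remove only the 2-O-benzyl group with BCl3 (1 equiv, −78 °C). This group is di-ortho-substituted, twisted out of plane and chelated to the carbonyl.
     - Methylate, then hydrogenolyse (H2, Pd/C), which also avoids any formaldehyde release in step 5.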